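## The problem

Target 30 is a humulane-type triene: an eleven-membered carbocycle in which C1 carries the exocyclic methylene, C2=C3 is an E-disubstituted olefin, C4 is the gem-dimethyl carbon, C5 the oxygen-bearing methine and C8(Me)=C9 an E-trisubstituted olefin, esterified at C5–O with vanillic acid. A synthesis has to close a medium ring that has no heteroatom seam, fix two endocyclic E double bonds, and place the 2-substituted 1,3-diene C1(=CH2)–C2=C3 directly beside the quaternary C4. C5 (R) is the only stereocentre. It is neopentylic and remote from every other reacting site, so it cannot steer anything; its configuration must come from a reagent and the olefin geometries from the mechanisms that form them. The skipped triene is prone to acid-triggered transannular cyclisation, the diene to cycloaddition and oxidation, the aryl ester to hydride, organometallic and strong alkoxide reagents, and the phenol must be masked during acylation. Diene, ester and free phenol therefore belong at the end and must be released under neutral or mildly basic conditions. The enabling feature is that C1 and the C8=C9 olefin stand 1,5 to each other across the C10–C11 bond, while C2 is an sp2 carbon that can be traced back to a carbonyl. A C1=C2 enolate and the C8=C9 olefin linked through C10–C11 are the product side of an oxy-Cope shift; its reactant side has a C2–C8 bond, that is, a seven-membered ring C2–C3–C4–C5–C6–C7–C8 with vinyl groups on C2 (with OH) and on C8 (with Me).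

## Retrosynthesis

Ester and phenol. The C5O–C(=O)Ar bond of 30 is cut last, giving dienol 25 and the acetyl-masked acid 27 (one step from vanillic acid 26) by way of ester 29. The ester cannot travel through hydride, enolate or organometallic steps, and an aryl acetate can be removed with methanol and a trace of carbonate, which the hindered neopentylic aroyl ester resists. The forward reaction must acylate a hindered secondary alcohol without acid.

Diene. The C2=C3 double bond of 25 (via silyl ether 24) is traced to a leaving group on C2 in allylic carbonate 23, which comes from alcohol 22 and enone 21. With C1 already sp2, the π-allyl unit C2–C1–CH2 has β-hydrogens only on C3, so elimination can give only one constitutional diene. Acid dehydration would trigger transannular chemistry, and a selenoxide route would run into [2,3] shifts. The forward step must deliver E geometry at C2=C3.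

C1 methylene. The exocyclic carbon of 21 is cut off as a Mannich unit, leading through amine 19 to ketone 18. The cut is chosen because the two α-positions of 18 differ sharply: C1 is an open methylene and C3 is neopentylic, so kinetic enolisation should pick C1.

Ring expansion (key cut). Ketone 18 is traced to the trans-1,2-divinylcycloheptanol 15 by reforming C2–C8 and breaking C10–C11. This replaces an end-to-end closure of an eleven-membered ring with the rearrangement of an unstrained seven-membered ring, and turns the C8=C9 geometry problem into a relative-configuration problem at two adjacent ring carbons. Both of these become sp2, so only C5 has to be carried as a stereocentre. A silyl ether protects C5–O because it survives KH and can later be removed with fluoride in the presence of the diene; a benzyl-type ether would need an oxidant or acid at that stage.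

Divinyl carbinol. The C2–vinyl bond of 15 is cut to give ketone 13 and vinylmagnesium bromide 14. The addition must place the new vinyl group anti to the C8 vinyl group. The configuration of C8 relative to C5 is irrelevant, since both trans-divinyl diastereomers collapse to the same 18.

Quaternary C8. The C8–vinyl bond of 13 is cut to the 2-methyl ketone 10 and phenyl vinyl sulfoxide 11 (through adduct 12). The methyl group is already in place, so only one alkylation at the more substituted α-carbon is needed.

Seven-membered ring. Ketone 10 is traced through alcohol 9 to cycloheptene 8, and the C2=C8 olefin of 8 is opened to diene 7 (ring-closing metathesis). A diester (Dieckmann) closure was weighed and set aside. Its open-chain precursor holds the C5 hydroxyl γ to an ester beside a gem-dimethyl group and should lactonise before it can be protected, and it would also require a decarboxylation and a separate regioselective C8 methylation. The metathesis route carries the C8 methyl from the start, and hydroboration fixes the ketone at C2 without ambiguity.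

C5 stereocentre and chain. Silyl ether 7 comes from alcohol 6, whose C5–H bond is cut to ketone 5. In 5 one flank is tertiary and the other primary, the best case for a CBS reduction. The C5–C6 bond of 5 is cut to acid chloride 2 (from acid 1) and the Grignard reagent 4 of bromide 3. All carbons of the ring except the two vinyl units and the exocyclic methylene are thus present after two steps.

## Roads not taken

Alternative 1: The C4–C5 bond is cut. In the forward direction the acyclic aldehyde (4E)-4,11-dimethyl-8-[(trimethylsilyl)methyl]dodeca-4,8,10-trienal A1 would be activated by BINOL with TiF4 and attacked by the far end (C4) of its own pentadienylsilane, giving (1R,3E,8E)-2,2,9-trimethyl-5-methylidenecycloundeca-3,8-dien-1-ol A2, which is identical with 25.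
- Merits: one step would make the ring, the C5 stereocentre and the complete diene, and A2 is two operations from the target. In step count this road is clearly better than the chosen one.
- Weak points: the bond must form at the fully substituted terminus C4, next to the new stereocentre, inside an eleven-membered transition state. The less hindered γ-position C2 is open and leads to a nine-membered ring. Enantioface control by a chiral Lewis acid on an enolisable aliphatic aldehyde in a high-dilution macrocyclisation is asked to do what is normally shown on simple intermolecular cases.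
- Comparison: the chosen plan is far longer, but ring size, C5 configuration and C8=C9 geometry each follow from a step with a known, separately testable bias.

Alternative 2: The C3–C4 bond is cut. The caesium salt of (3R,6E,11E)-3-{[4-(tert-butyldimethylsilyloxy)-3-methoxybenzoyl]oxy}-2,2,6-trimethyl-10-oxo-12-(phenylsulfonyl)dodeca-6,11-dienoic acid A3 would be oxidised under visible light by Ir[dF(CF3)ppy]2(dtbbpy)PF6. Loss of CO2 gives the tertiary C4 radical, which adds to C3 of the β-sulfonyl enone and expels the sulfonyl radical, giving (1R,3E,8E)-2,2,9-trimethyl-5-oxocycloundeca-3,8-dien-1-yl 4-(tert-butyldimethylsilyloxy)-3-methoxybenzoate A4.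
- Merits: a radical forms the quaternary-to-sp2 bond with little regard for crowding. The E-C2=C3 olefin comes directly from addition–elimination, which is the stage where the chosen plan is weakest and spends three steps. The ester is already in place, and the C8=C9 olefin is made in an open chain where E control is routine.
- Weak points: an eleven-membered radical closure competes with reduction and hydrogen transfer. The C4 radical is β to the acyloxy group and can undergo a 1,2-acyloxy shift. C1 must still be methylenated with an ylide in the presence of the aryl ester.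
- Comparison: the chosen plan forms its medium ring without dilution and never exposes the ester to carbon nucleophiles, at the price of a longer end-game.

Alternative 3: The C6–C7 bond is cut after a formal ring enlargement. Pd(PPh3)4 would ionise the allylic C7–O bond of the thirteen-membered lactone (6E,11E)-5,5,12-trimethyl-8-methylidene-1-oxacyclotrideca-6,11-diene-2,4-dione A5. CO2 is lost and the C5 ketone enolate attacks C7, giving (3E,8E)-2,2,9-trimethyl-5-methylidenecycloundeca-3,8-dien-1-one A6.
- Merits: the large ring is first made by acylation. The enolate is regiodefined because C4 is quaternary, and the diene is present before the carbocycle forms. A6 could be reduced with the same tertiary-versus-primary bias that the chosen plan uses on ketone 5. The road is probably shorter.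
- Weak points: contraction from thirteen to eleven members raises strain, so collapse of the ion pair competes with enolate protonation, O-allylation, β-hydride loss and attack at C9. Syn/anti isomerisation of the allyl unit can erode C8=C9 geometry. A6 is achiral, so the only stereocentre is set last on a conformationally mobile medium-ring ketone.
- Comparison: the chosen plan fixes C8=C9 through a chair transition state in a unimolecular step and sets C5 early, where enantiomeric purity can be checked and upgraded.

Key step: step 11

Remark on labels: C1–C11 in the prose are the ring atoms of 30 as defined above; locants inside systematic names follow the name.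
Remark on stereochemistry (assumption): the configuration of C8 relative to C5 is not controlled in step 8 and need not be, because C8 becomes sp2 in step 11. Such mixtures are carried on together and their SMILES leave the uncontrolled centres open. Compounds 15 and 16 are drawn as the (1S,2R,5R) member of the trans-divinyl pair; the (1R,2S,5R) member accompanies it.
Remark on supply: 1, 3, 11, 14 and 26 are taken to be catalogue chemicals.

## Route

Step 1
Reactants: 1 2,2-dimethylpent-4-enoic acid
Product: 2 2,2-dimethylpent-4-enoyl chloride
Conditions: (COCl)2, DMF (cat.), CH2Cl2, 0 °C to rt; used crude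
Reagents that add atoms: oxalyl chloride, O=C(Cl)C(=O)Cl
Why: Acid chloride formation through the chloroiminium (Vilsmeier-type) species; the α-carbon is quaternary, so no ketene can form, and the terminal alkene is inert.

Step 2
Reactants: 2 2,2-dimethylpent-4-enoyl chloride; 3 4-bromo-2-methylbut-1-ene
Product: 5 2,6,6-trimethylnona-1,8-dien-5-one, via 3-methylbut-3-enylmagnesium bromide 4 (not isolated)
Conditions: 3, Mg, THF, 40 °C; then 2, CuI (5 mol %), THF, −40 to 0 °C
Reagents that add atoms: magnesium, [Mg] (held only by intermediate 4)
Why: Copper-catalysed acylation of a Grignard reagent by an acid chloride; the ketone formed is flanked by a quaternary carbon and resists a second addition, and the homoallyl/cyclopropylcarbinyl equilibration of 4 is degenerate.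

Step 3
Reactants: 5 2,6,6-trimethylnona-1,8-dien-5-one
Product: 6 (5R)-2,6,6-trimethylnona-1,8-dien-5-ol
Conditions: (S)-2-methyl-CBS-oxazaborolidine (20 mol %), catecholborane, toluene, −78 to −20 °C; then aq NaOH
Reagents that add atoms: none
Why: Corey–Bakshi–Shibata reduction; the ketone binds the catalyst boron with its tertiary arm (C4 side) away from the ring system and hydride goes to the face that gives the 5R carbinol, by analogy with tert-butyl methyl ketone, while catecholborane is used because it does not hydroborate the two alkenes.

Step 4
Reactants: 6 (5R)-2,6,6-trimethylnona-1,8-dien-5-ol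
Product: 7 tert-butyldimethyl{[(5R)-2,6,6-trimethylnona-1,8-dien-5-yl]oxy}silane
Conditions: TBSOTf, 2,6-lutidine, CH2Cl2, 0 °C to rt
Reagents that add atoms: tert-butyldimethylsilyl trifluoromethanesulfonate, CC(C)(C)[Si](C)(C)OS(=O)(=O)C(F)(F)F
Why: Silylation of a hindered secondary alcohol with the silyl triflate; the O–H bond alone reacts, so C5 keeps its configuration.

Step 5
Reactants: 7 tert-butyldimethyl{[(5R)-2,6,6-trimethylnona-1,8-dien-5-yl]oxy}silane
Product: 8 tert-butyldimethyl{[(1R)-2,2,5-trimethylcyclohept-4-en-1-yl]oxy}silane
Conditions: second-generation Grubbs catalyst (3 mol %), CH2Cl2 (0.01 M), 40 °C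
Reagents that add atoms: none
Why: Ring-closing metathesis of a mono- and a 1,1-disubstituted alkene to a trisubstituted cycloheptene, helped by the gem-dimethyl group and driven by loss of ethene.

Step 6
Reactants: 8 tert-butyldimethyl{[(1R)-2,2,5-trimethylcyclohept-4-en-1-yl]oxy}silane
Product: 9 (5R)-5-[(tert-butyldimethylsilyl)oxy]-2,6,6-trimethylcycloheptan-1-ol (1,2-trans, both diastereomers)
Conditions: BH3·THF, THF, 0 °C to rt; then NaOH, H2O2, 0 °C to rt
Reagents that add atoms: hydrogen peroxide, OO
Why: Brown hydroboration puts boron on the less substituted olefinic carbon (C2) and oxidation with retention gives the trans-2-methyl carbinol; the face taken relative to C5 does not matter because both new centres are remade later.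

Step 7
Reactants: 9 (5R)-5-[(tert-butyldimethylsilyl)oxy]-2,6,6-trimethylcycloheptan-1-ol
Product: 10 (5R)-5-[(tert-butyldimethylsilyl)oxy]-2,6,6-trimethylcycloheptan-1-one (both C2 epimers)
Conditions: Dess–Martin periodinane, CH2Cl2, 0 °C to rt
Reagents that add atoms: none
Why: Dess–Martin oxidation of a secondary alcohol under neutral conditions that leave the silyl ether untouched.

Step 8
Reactants: 10 (5R)-5-[(tert-butyldimethylsilyl)oxy]-2,6,6-trimethylcycloheptan-1-one; 11 phenyl vinyl sulfoxide
Product: 12 (5R)-5-[(tert-butyldimethylsilyl)oxy]-2,6,6-trimethyl-2-[2-(phenylsulfinyl)ethyl]cycloheptan-1-one (diastereomers at C2 and sulfur)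
Conditions: NaH, DME, 80 °C; then 11, 0 °C to rt; aq NH4Cl
Reagents that add atoms: none
Why: Michael addition of the more substituted sodium enolate, formed under equilibrating conditions, to the vinyl sulfoxide as a vinyl cation equivalent; the competing C3 enolate is neopentylic and adds more slowly, and the configuration of the new quaternary C8 relative to C5 is uncontrolled and irrelevant.

Step 9
Reactants: 12 (5R)-5-[(tert-butyldimethylsilyl)oxy]-2,6,6-trimethyl-2-[2-(phenylsulfinyl)ethyl]cycloheptan-1-one
Product: 13 (5R)-5-[(tert-butyldimethylsilyl)oxy]-2-ethenyl-2,6,6-trimethylcycloheptan-1-one (both C2 epimers)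
Conditions: toluene, CaCO3, 110 °C
Reagents that add atoms: none
Why: Thermal syn-elimination of the sulfoxide; the only β-hydrogens lie on the CH2 next to the quaternary carbon, so only the vinyl group can form.

Step 10
Reactants: 13 (5R)-5-[(tert-butyldimethylsilyl)oxy]-2-ethenyl-2,6,6-trimethylcycloheptan-1-one; 14 vinylmagnesium bromide
Product: 15 (1S,2R,5R)- and (1R,2S,5R)-5-[(tert-butyldimethylsilyl)oxy]-1,2-diethenyl-2,6,6-trimethylcycloheptan-1-ol (trans-divinyl pair, hydroxyl trans to the C2 methyl)
Conditions: CeCl3, THF, rt; 14, −78 °C; then 13, −78 to 0 °C; aq NH4Cl; chromatography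
Reagents that add atoms: none
Why: CeCl3-mediated 1,2-addition of the Grignard reagent suppresses enolisation of the hindered ketone; Felkin–Anh-type attack anti to the α-vinyl group (the better σ-acceptor and the substituent more at ease pseudo-axial) should favour the trans-divinyl carbinols, which arise from both epimers of 13 and are separated from the cis pair.

Step 11
Reactants: 15 5-[(tert-butyldimethylsilyl)oxy]-1,2-diethenyl-2,6,6-trimethylcycloheptan-1-ol (trans-divinyl pair)
Product: 18 (5E,9R)-9-[(tert-butyldimethylsilyl)oxy]-6,10,10-trimethylcycloundec-5-en-1-one, via potassium alkoxide 16 (not isolated), via potassium enolate 17 (not isolated)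
Conditions: KH, 18-crown-6, THF, 0 to 50 °C; then aq NH4Cl, −78 °C
Reagents that add atoms: potassium hydride, [KH] (potassium is held only by intermediates 16 and 17)
Why: KH deprotonates the tertiary alcohol and 18-crown-6 separates the potassium ion from alkoxide 16, which weakens the C2–C8 bond and accelerates the [3,3] shift far beyond the neutral alcohol. The shift is concerted: C10–C11 forms between the two vinyl termini as C2–C8 breaks, giving the C1=C2 enolate 17 and, after protonation, ketone 18; because the product is an enolate the step is irreversible. The closest known reaction type is the anionic oxy-Cope ring expansion of 1,2-dialkenylcycloalkanols to medium-ring E-cycloalkenones. The eleven-membered ring is not closed end to end; it arises by four-carbon expansion of the seven-membered ring through a six-centre chair transition state, so no dilution is needed. No stereocentre is created: C2 and C8 become sp2 and C5 is a spectator. The selectivity required is E geometry at C8=C9, which follows when the ring bonds C2–C3 and C8–C7 sit pseudo-equatorial in the chair and the oxide and the C8 methyl pseudo-axial, placing C7 trans to C10. Only the trans-divinyl relative configuration secured in step 10 can adopt this arrangement, and both trans diastereomers give the same 18. The silyl ether has no acidic β-hydrogen and is stable to KH.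

Step 12
Reactants: 18 (5E,9R)-9-[(tert-butyldimethylsilyl)oxy]-6,10,10-trimethylcycloundec-5-en-1-one
Product: 19 (5E,9R)-9-[(tert-butyldimethylsilyl)oxy]-2-[(dimethylamino)methyl]-6,10,10-trimethylcycloundec-5-en-1-one (both C2 epimers)
Conditions: LiN(iPr)2, THF, −78 °C; then CH2=NMe2+ I− (Eschenmoser's salt), −78 °C to rt
Reagents that add atoms: dimethylmethylideneammonium iodide, C=[N+](C)C.[I-]
Why: Kinetic deprotonation takes a C1 proton because the C3 methylene is shielded by quaternary C4, and the lithium enolate undergoes a Mannich reaction with the preformed iminium salt.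

Step 13
Reactants: 19 (5E,9R)-9-[(tert-butyldimethylsilyl)oxy]-2-[(dimethylamino)methyl]-6,10,10-trimethylcycloundec-5-en-1-one
Product: 21 (5E,9R)-9-[(tert-butyldimethylsilyl)oxy]-6,10,10-trimethyl-2-methylidenecycloundec-5-en-1-one, via trimethylammonium iodide 20 (not isolated)
Conditions: MeI, CH2Cl2, rt; then aq NaHCO3, rt
Reagents that add atoms: iodomethane, CI (its methyl group is held only by intermediate 20)
Why: Quaternisation followed by Hofmann-type (E1cB) loss of trimethylamine from the β-ammonio ketone under mild bicarbonate conditions gives the exocyclic enone.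

Step 14
Reactants: 21 (5E,9R)-9-[(tert-butyldimethylsilyl)oxy]-6,10,10-trimethyl-2-methylidenecycloundec-5-en-1-one
Product: 22 (5E,9R)-9-[(tert-butyldimethylsilyl)oxy]-6,10,10-trimethyl-2-methylidenecycloundec-5-en-1-ol (both C1 epimers)
Conditions: NaBH4, CeCl3·7H2O, MeOH, −78 to 0 °C
Reagents that add atoms: none
Why: Luche reduction; CeCl3 directs borohydride to 1,2-attack on the enone, and the new carbinol centre, formed as a mixture, is destroyed in step 16.

Step 15
Reactants: 22 (5E,9R)-9-[(tert-butyldimethylsilyl)oxy]-6,10,10-trimethyl-2-methylidenecycloundec-5-en-1-ol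
Product: 23 (5E,9R)-9-[(tert-butyldimethylsilyl)oxy]-6,10,10-trimethyl-2-methylidenecycloundec-5-en-1-yl methyl carbonate (both C1 epimers)
Conditions: ClCO2Me, pyridine, DMAP (cat.), CH2Cl2, 0 °C
Reagents that add atoms: methyl chloroformate, COC(=O)Cl
Why: Acylation of the allylic alcohol to the carbonate, which ionises readily with zerovalent palladium and releases its own base on loss of CO2.

Step 16
Reactants: 23 (5E,9R)-9-[(tert-butyldimethylsilyl)oxy]-6,10,10-trimethyl-2-methylidenecycloundec-5-en-1-yl methyl carbonate
Product: 24 tert-butyldimethyl{[(1R,3E,8E)-2,2,9-trimethyl-5-methylidenecycloundeca-3,8-dien-1-yl]oxy}silane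
Conditions: Pd(PPh3)4 (10 mol %), 1,4-dioxane, 90 °C
Reagents that add atoms: none
Why: Zerovalent palladium ionises the carbonate (Tsuji–Trost) to a π-allyl complex over C2, C1 and the exocyclic carbon; the only hydrogens β to palladium are on C3, so β-hydride loss can give only the C1(=CH2)–C2=C3 diene, and E geometry is expected because C1 and quaternary C4 lie anti in the syn-periplanar Pd–C2–C3–H arrangement.

Step 17
Reactants: 24 tert-butyldimethyl{[(1R,3E,8E)-2,2,9-trimethyl-5-methylidenecycloundeca-3,8-dien-1-yl]oxy}silane
Product: 25 (1R,3E,8E)-2,2,9-trimethyl-5-methylidenecycloundeca-3,8-dien-1-ol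
Conditions: Bu4NF, THF, rt to 45 °C
Reagents that add atoms: none
Why: Fluoride cleaves the Si–O bond in a slightly basic medium, so the acid-sensitive triene never meets a proton source strong enough to start transannular cyclisation.

Step 18
Reactants: 26 vanillic acid
Product: 27 4-acetoxy-3-methoxybenzoic acid
Conditions: Ac2O, pyridine, rt; then H2O
Reagents that add atoms: acetic anhydride, CC(=O)OC(C)=O
Why: Acetylation of the phenol; the mixed anhydride formed at the carboxyl group is hydrolysed on aqueous work-up.

Step 19
Reactants: 25 (1R,3E,8E)-2,2,9-trimethyl-5-methylidenecycloundeca-3,8-dien-1-ol; 27 4-acetoxy-3-methoxybenzoic acid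
Product: 29 (1R,3E,8E)-2,2,9-trimethyl-5-methylidenecycloundeca-3,8-dien-1-yl 4-acetoxy-3-methoxybenzoate, via 4-acetoxy-3-methoxybenzoyl chloride 28 (not isolated)
Conditions: 27, (COCl)2, DMF (cat.), CH2Cl2, 0 °C to rt, evaporate; then 25, Et3N, DMAP, CH2Cl2, rt to 40 °C
Reagents that add atoms: oxalyl chloride, O=C(Cl)C(=O)Cl (chlorine is held only by intermediate 28)
Why: DMAP-catalysed acylation of the neopentylic alcohol through the acylpyridinium ion under basic conditions; no bond to C5 is broken, so its configuration is retained.

Step 20
Reactants: 29 (1R,3E,8E)-2,2,9-trimethyl-5-methylidenecycloundeca-3,8-dien-1-yl 4-acetoxy-3-methoxybenzoate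
Product: 30 (1R,3E,8E)-2,2,9-trimethyl-5-methylidenecycloundeca-3,8-dien-1-yl 4-hydroxy-3-methoxybenzoate
Conditions: K2CO3 (0.2 equiv), MeOH, 0 °C
Reagents that add atoms: none
Why: Base-catalysed methanolysis of the aryl acetate, an activated ester, is much faster than transesterification of the hindered neopentylic benzoate, whose carbonyl is further deactivated once the para-phenoxide forms.

## Compound list

1 | 2,2-dimethylpent-4-enoic acid | C=CCC(C)(C)C(=O)O | starting material
2 | 2,2-dimethylpent-4-enoyl chloride | C=CCC(C)(C)C(=O)Cl | intermediate
3 | 4-bromo-2-methylbut-1-ene | C=C(C)CCBr | starting material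
4 | 3-methylbut-3-enylmagnesium bromide (not isolated) | C=C(C)CC[Mg]Br | intermediate
5 | 2,6,6-trimethylnona-1,8-dien-5-one | C=CCC(C)(C)C(=O)CCC(C)=C | intermediate
6 | (5R)-2,6,6-trimethylnona-1,8-dien-5-ol | C=CCC(C)(C)[C@H](O)CCC(C)=C | intermediate
7 | tert-butyldimethyl{[(5R)-2,6,6-trimethylnona-1,8-dien-5-yl]oxy}silane | C=CCC(C)(C)[C@H](O[Si](C)(C)C(C)(C)C)CCC(C)=C | intermediate
8 | tert-butyldimethyl{[(1R)-2,2,5-trimethylcyclohept-4-en-1-yl]oxy}silane | CC1=CCC(C)(C)[C@H](O[Si](C)(C)C(C)(C)C)CC1 | intermediate
9 | (5R)-5-[(tert-butyldimethylsilyl)oxy]-2,6,6-trimethylcycloheptan-1-ol, 1,2-trans, both diastereomers | OC1CC(C)(C)[C@H](O[Si](C)(C)C(C)(C)C)CCC1C | intermediate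
10 | (5R)-5-[(tert-butyldimethylsilyl)oxy]-2,6,6-trimethylcycloheptan-1-one, both C2 epimers | O=C1CC(C)(C)[C@H](O[Si](C)(C)C(C)(C)C)CCC1C | intermediate
11 | phenyl vinyl sulfoxide, racemic | C=CS(=O)c1ccccc1 | starting material
12 | (5R)-5-[(tert-butyldimethylsilyl)oxy]-2,6,6-trimethyl-2-[2-(phenylsulfinyl)ethyl]cycloheptan-1-one, diastereomers at C2 and sulfur | O=C1CC(C)(C)[C@H](O[Si](C)(C)C(C)(C)C)CCC1(C)CCS(=O)c1ccccc1 | intermediate
13 | (5R)-5-[(tert-butyldimethylsilyl)oxy]-2-ethenyl-2,6,6-trimethylcycloheptan-1-one, both C2 epimers | O=C1CC(C)(C)[C@H](O[Si](C)(C)C(C)(C)C)CCC1(C)C=C | intermediate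
14 | vinylmagnesium bromide | C=C[Mg]Br | starting material
15 | (1S,2R,5R)-5-[(tert-butyldimethylsilyl)oxy]-1,2-diethenyl-2,6,6-trimethylcycloheptan-1-ol, with its (1R,2S,5R) companion (trans-divinyl pair) | O[C@]1(C=C)CC(C)(C)[C@H](O[Si](C)(C)C(C)(C)C)CC[C@]1(C)C=C | intermediate
16 | potassium (1S,2R,5R)-5-[(tert-butyldimethylsilyl)oxy]-1,2-diethenyl-2,6,6-trimethylcycloheptan-1-olate, with its (1R,2S,5R) companion (not isolated) | [K+].[O-][C@]1(C=C)CC(C)(C)[C@H](O[Si](C)(C)C(C)(C)C)CC[C@]1(C)C=C | intermediate
17 | potassium (5E,9R)-9-[(tert-butyldimethylsilyl)oxy]-6,10,10-trimethylcycloundeca-1,5-dien-1-olate (not isolated) | [K+].[O-]C1=CCC/C=C(C)/CC[C@@H](O[Si](C)(C)C(C)(C)C)C(C)(C)C1 | intermediate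
18 | (5E,9R)-9-[(tert-butyldimethylsilyl)oxy]-6,10,10-trimethylcycloundec-5-en-1-one | O=C1CC(C)(C)[C@H](O[Si](C)(C)C(C)(C)C)CC/C(C)=C/CCC1 | intermediate
19 | (5E,9R)-9-[(tert-butyldimethylsilyl)oxy]-2-[(dimethylamino)methyl]-6,10,10-trimethylcycloundec-5-en-1-one, both C2 epimers | O=C1CC(C)(C)[C@H](O[Si](C)(C)C(C)(C)C)CC/C(C)=C/CCC1CN(C)C | intermediate
20 | 1-[(5E,9R)-9-[(tert-butyldimethylsilyl)oxy]-6,10,10-trimethyl-1-oxocycloundec-5-en-2-yl]-N,N,N-trimethylmethanaminium iodide (not isolated) | O=C1CC(C)(C)[C@H](O[Si](C)(C)C(C)(C)C)CC/C(C)=C/CCC1C[N+](C)(C)C.[I-] | intermediate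
21 | (5E,9R)-9-[(tert-butyldimethylsilyl)oxy]-6,10,10-trimethyl-2-methylidenecycloundec-5-en-1-one | O=C1CC(C)(C)[C@H](O[Si](C)(C)C(C)(C)C)CC/C(C)=C/CCC1=C | intermediate
22 | (5E,9R)-9-[(tert-butyldimethylsilyl)oxy]-6,10,10-trimethyl-2-methylidenecycloundec-5-en-1-ol, both C1 epimers | OC1CC(C)(C)[C@H](O[Si](C)(C)C(C)(C)C)CC/C(C)=C/CCC1=C | intermediate
23 | (5E,9R)-9-[(tert-butyldimethylsilyl)oxy]-6,10,10-trimethyl-2-methylidenecycloundec-5-en-1-yl methyl carbonate, both C1 epimers | COC(=O)OC1CC(C)(C)[C@H](O[Si](C)(C)C(C)(C)C)CC/C(C)=C/CCC1=C | intermediate
24 | tert-butyldimethyl{[(1R,3E,8E)-2,2,9-trimethyl-5-methylidenecycloundeca-3,8-dien-1-yl]oxy}silane | C=C1/C=C/C(C)(C)[C@H](O[Si](C)(C)C(C)(C)C)CC/C(C)=C/CC1 | intermediate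
25 | (1R,3E,8E)-2,2,9-trimethyl-5-methylidenecycloundeca-3,8-dien-1-ol | C=C1/C=C/C(C)(C)[C@H](O)CC/C(C)=C/CC1 | intermediate
26 | vanillic acid (4-hydroxy-3-methoxybenzoic acid) | COc1cc(C(=O)O)ccc1O | starting material
27 | 4-acetoxy-3-methoxybenzoic acid | COc1cc(C(=O)O)ccc1OC(C)=O | intermediate
28 | 4-acetoxy-3-methoxybenzoyl chloride (not isolated) | COc1cc(C(=O)Cl)ccc1OC(C)=O | intermediate
29 | (1R,3E,8E)-2,2,9-trimethyl-5-methylidenecycloundeca-3,8-dien-1-yl 4-acetoxy-3-methoxybenzoate | C=C1/C=C/C(C)(C)[C@H](OC(=O)c2ccc(OC(C)=O)c(OC)c2)CC/C(C)=C/CC1 | intermediate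
30 | (1R,3E,8E)-2,2,9-trimethyl-5-methylidenecycloundeca-3,8-dien-1-yl 4-hydroxy-3-methoxybenzoate | C=C1/C=C/C(C)(C)[C@H](OC(=O)c2ccc(O)c(OC)c2)CC/C(C)=C/CC1 | target

## Step count and risks

Total step count: 20. Longest linear sequence: 19 steps (steps 1 to 17, 19 and 20; step 18 prepares the acyl partner).

Least certain steps:

Step 11 (key step). The most likely failure is loss of the concerted course: partial heterolysis of the C2–C8 bond in the crown-separated alkoxide to an enone/allyl-anion pair that recombines outside the chair. Any cis-divinyl material left from step 10 could also react through a chair with C7–C8 pseudo-axial. Either process erodes E selectivity at C8=C9. A slow shift would also give time for silyl transfer from the C5 oxygen to the C2 oxide. The fallback is the neutral, thermal siloxy-Cope variant, which sets out from 15. Silylation with Me3SiCl and imidazole gives the 1-(trimethylsilyloxy)-1,2-divinylcycloheptane F1. Heating in 1,2-dichlorobenzene at about 220 °C in a sealed tube sends it through the same chair, without a charge to promote fragmentation, to the trimethylsilyl enol ether of the cycloundecenone F2. Brief K2CO3 in MeOH then frees the ketone, and the route is rejoined at 18.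

Step 10. Facial discrimination between the α-methyl and α-vinyl groups may be poor because the two are similar in size, and the hindered ketone may enolise instead of adding. The fallback changes the nucleophile class and sets out from 13. Ethynylmagnesium bromide with CeCl3 is a slender, rod-like reagent that responds to torsional factors more than to bulk and gives propargylic carbinols that are usually easier to separate; it would give the 1-ethynyl-2-vinylcycloheptanol F3. Hydroalumination of the propargylic alcohol with NaAlH2(OCH2CH2OMe)2 in THF then gives the vinyl carbinol, rejoining the route at 15.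

Step 16. Geometric control at the new C2=C3 bond may be lost during β-hydride elimination within the medium ring, or methoxide may capture the π-allyl complex and divert material to an allyl methyl ether. The fallback sets the geometry in a different event and sets out from 21. KN(SiMe3)2 and PhNTf2 at −78 °C enolise the only position that carries α-hydrogens (C3, since C1 is sp2) and give the cross-conjugated dienyl triflate F4, with oxygen expected syn to C4 so that C1 and C4 stay apart. Palladium-catalysed formate reduction (Pd(OAc)2, PPh3, HCO2H, Bu3N, DMF, 60 °C) replaces the triflate by hydrogen with retention, rejoining the route at 24.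

Step 8. Conjugate addition of the hindered, tetrasubstituted enolate to the weakly electrophilic vinyl sulfoxide may be sluggish, and proton shuttling may let the C3 enolate or a second addition compete. The fallback uses a regiodefined enolate and an aldol-based vinylation and sets out from 10. Me3SiCl and Et3N in hot DMF give the more substituted trimethylsilyl enol ether F5. MeLi releases the lithium enolate, which adds to (phenylselanyl)acetaldehyde to give the β-hydroxy selenide F6. MsCl and Et3N then cause anti elimination of the hydroxyl and selanyl groups to the vinyl group, rejoining the route at 13.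

Step 19. Acylation of the neopentylic C5 hydroxyl may be slow enough for DMAP-mediated acetyl transfer from the aryl acetate to cap the alcohol as its acetate. The fallback removes the transferable acyl group from the partner and sets out from 26 and 25. TBSCl and imidazole silylate both acidic sites of 26 to the silyl ester silyl ether F7, and K2CO3 in aqueous MeOH frees the carboxyl group to give 4-(tert-butyldimethylsilyloxy)-3-methoxybenzoic acid F8. Yamaguchi esterification with 25 (2,4,6-trichlorobenzoyl chloride, Et3N, then DMAP, toluene, 80 °C) gives the silyl-protected vanillate F9. Bu4NF buffered with AcOH at 0 °C then releases the phenol, rejoining the route at 30.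

## Further compounds

F1 | step 11 | (1S,2R,5R)-5-[(tert-butyldimethylsilyl)oxy]-1,2-diethenyl-2,6,6-trimethyl-1-[(trimethylsilyl)oxy]cycloheptane, with its (1R,2S,5R) companion | C[Si](C)(C)O[C@]1(C=C)CC(C)(C)[C@H](O[Si](C)(C)C(C)(C)C)CC[C@]1(C)C=C
F2 | step 11 | tert-butyldimethyl{[(1R,8E)-2,2,9-trimethyl-4-[(trimethylsilyl)oxy]cycloundeca-4,8-dien-1-yl]oxy}silane | C[Si](C)(C)OC1=CCC/C=C(C)/CC[C@@H](O[Si](C)(C)C(C)(C)C)C(C)(C)C1
F3 | step 10 | (1S,2R,5R)-5-[(tert-butyldimethylsilyl)oxy]-2-ethenyl-1-ethynyl-2,6,6-trimethylcycloheptan-1-ol, with its (1R,2S,5R) companion | O[C@]1(C#C)CC(C)(C)[C@H](O[Si](C)(C)C(C)(C)C)CC[C@]1(C)C=C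
F4 | step 16 | (1Z,4R,7E)-4-[(tert-butyldimethylsilyl)oxy]-3,3,7-trimethyl-11-methylidenecycloundeca-1,7-dien-1-yl trifluoromethanesulfonate | C=C1CC/C=C(C)/CC[C@@H](O[Si](C)(C)C(C)(C)C)C(C)(C)/C=C1\OS(=O)(=O)C(F)(F)F
F5 | step 8 | tert-butyldimethyl{[(1R)-2,2,5-trimethyl-4-[(trimethylsilyl)oxy]cyclohept-4-en-1-yl]oxy}silane | C[Si](C)(C)OC1=C(C)CC[C@@H](O[Si](C)(C)C(C)(C)C)C(C)(C)C1
F6 | step 8 | (5R)-5-[(tert-butyldimethylsilyl)oxy]-2-[1-hydroxy-2-(phenylselanyl)ethyl]-2,6,6-trimethylcycloheptan-1-one, mixture of diastereomers | O=C1CC(C)(C)[C@H](O[Si](C)(C)C(C)(C)C)CCC1(C)C(O)C[Se]c1ccccc1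
F7 | step 19 | tert-butyldimethylsilyl 4-[(tert-butyldimethylsilyl)oxy]-3-methoxybenzoate | COc1cc(C(=O)O[Si](C)(C)C(C)(C)C)ccc1O[Si](C)(C)C(C)(C)C
F8 | step 19 | 4-[(tert-butyldimethylsilyl)oxy]-3-methoxybenzoic acid | COc1cc(C(=O)O)ccc1O[Si](C)(C)C(C)(C)C
F9 | step 19 | (1R,3E,8E)-2,2,9-trimethyl-5-methylidenecycloundeca-3,8-dien-1-yl 4-[(tert-butyldimethylsilyl)oxy]-3-methoxybenzoate | C=C1/C=C/C(C)(C)[C@H](OC(=O)c2ccc(O[Si](C)(C)C(C)(C)C)c(OC)c2)CC/C(C)=C/CC1
A1 | alternative 1 | (4E)-4,11-dimethyl-8-[(trimethylsilyl)methyl]dodeca-4,8,10-trienal | O=CCC/C(C)=C/CCC(C[Si](C)(C)C)=CC=C(C)C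
A2 | alternative 1 | (1R,3E,8E)-2,2,9-trimethyl-5-methylidenecycloundeca-3,8-dien-1-ol (identical with 25) | C=C1/C=C/C(C)(C)[C@H](O)CC/C(C)=C/CC1
A3 | alternative 2 | (3R,6E,11E)-3-{[4-(tert-butyldimethylsilyloxy)-3-methoxybenzoyl]oxy}-2,2,6-trimethyl-10-oxo-12-(phenylsulfonyl)dodeca-6,11-dienoic acid | OC(=O)C(C)(C)[C@H](OC(=O)c1ccc(O[Si](C)(C)C(C)(C)C)c(OC)c1)CC/C(C)=C/CCC(=O)/C=C/S(=O)(=O)c1ccccc1
A4 | alternative 2 | (1R,3E,8E)-2,2,9-trimethyl-5-oxocycloundeca-3,8-dien-1-yl 4-(tert-butyldimethylsilyloxy)-3-methoxybenzoate | O=C1/C=C/C(C)(C)[C@H](OC(=O)c2ccc(O[Si](C)(C)C(C)(C)C)c(OC)c2)CC/C(C)=C/CC1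
A5 | alternative 3 | (6E,11E)-5,5,12-trimethyl-8-methylidene-1-oxacyclotrideca-6,11-diene-2,4-dione | O=C1CC(=O)OC/C(C)=C/CCC(=C)/C=C/C1(C)C
A6 | alternative 3 | (3E,8E)-2,2,9-trimethyl-5-methylidenecycloundeca-3,8-dien-1-one | O=C1CC/C(C)=C/CCC(=C)/C=C/C1(C)C
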